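**Retrosynthetic overview**

- The target is reached from the all-trans 2-aryl-3-(acetoxymethyl)-4-(4-methoxybenzoyl)tetrahydrofuran by chelation-controlled reduction at Cα, acetylation and phenol desilylation; the C9 acetate comes from a C9 bromide.
- The strategy rests on this feature: in the ring O1–C2(aryl)–C3(C9H2OAc)–C4(Cα)–C5H2, C4 lies α to a Cα ketone and C3–C9 maps onto a vinyl group on the O1-bearing carbinol C2. The only ring is therefore closed at C3–C4 by a 5-exo radical cyclisation with bromine atom transfer, where an enolate at C4 would expel O1.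
- The α-bromo-β-(1-arylallyloxy) ketone comes from the β-alkoxy ketone, itself the oxa-Michael adduct of (R)-1-arylprop-2-en-1-ol and 4-methoxyphenyl vinyl ketone.
- The allylic alcohol comes from silylated 4-hydroxybenzaldehyde by catalytic enantioselective vinylation; the vinyl ketone comes from 4'-methoxyacetophenone by Mannich methylenation.

Key step: step 6

Remark on the chemistry: the phenol is carried as its triisopropylsilyl ether, because a tert-butyldimethylsilyl aryl ether is unlikely to survive acetate in DMF and DBU later in the route.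
Remark on the chemistry: the α-bromo ketone is used as the mixture of bromide epimers, since that centre becomes a planar radical.
Remark on the chemistry: the (2R) amino alcohol ligand is assumed to deliver vinyl to the Re face of the aldehyde, mirroring the Si-face alkyl delivery of its (2S) antipode; the antipodal ligand would be used if the alcohol proves to be (S).
Remark on the chemistry: C4 is fixed for good only in step 7. The bromide from the radical closure is carried forward unfractionated, and its 3,4-cis epimer is numbered at the step that consumes it.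

**Route**

Step 1
Reactants: 1 4-hydroxybenzaldehyde
Product: 2 4-(triisopropylsilyloxy)benzaldehyde
Conditions: iPr3SiCl, imidazole, DMF, 0 °C → rt
Reagents that add atoms: chlorotriisopropylsilane, CC(C)[Si](Cl)(C(C)C)C(C)C
Why: Imidazole-mediated O-silylation of the phenol; the hindered aryl silyl ether should withstand the organozinc, the amide base, acetate in dry DMF and DBU, and still leave with buffered fluoride at the end.

Step 2
Reactants: 2 4-(triisopropylsilyloxy)benzaldehyde; 3 vinylmagnesium bromide
Product: 5 (R)-1-[4-(triisopropylsilyloxy)phenyl]prop-2-en-1-ol, via divinylzinc 4 (not isolated)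
Conditions: 3, ZnCl2, THF, 0 °C, then 1,4-dioxane and filtration of the magnesium salts; 2, (2R)-(+)-3-exo-(dimethylamino)isoborneol (10 mol%), toluene, −20 → 0 °C; aq. NH4Cl
Reagents that add atoms: none
Why: Amino-alcohol-catalysed enantioselective addition of a diorganozinc to an aldehyde; the zinc aminoalkoxide of the (2R) ligand should deliver vinyl to the Re face and set the (R) carbinol that becomes C2, and removal of the magnesium salts suppresses the uncatalysed racemic addition.

Step 3
Reactants: 6 4'-methoxyacetophenone
Product: 8 1-(4-methoxyphenyl)prop-2-en-1-one, via Mannich base 7 (not isolated)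
Conditions: (CH2O)n, iPr2NH2+ CF3CO2− (1 equiv), CF3CO2H (10 mol%), THF, reflux; used fresh, trace of BHT
Reagents that add atoms: paraformaldehyde (as formaldehyde), C=O
Why: Mannich reaction at the only enolisable position followed by β-elimination of diisopropylamine from the hindered Mannich base (direct α-methylenation), which should give the aryl vinyl ketone in one operation.

Step 4
Reactants: 5 (R)-1-[4-(triisopropylsilyloxy)phenyl]prop-2-en-1-ol; 8 1-(4-methoxyphenyl)prop-2-en-1-one
Product: 9 1-(4-methoxyphenyl)-3-{(1R)-1-[4-(triisopropylsilyloxy)phenyl]prop-2-enyloxy}propan-1-one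
Conditions: PMe3 (10 mol%), THF, 0 °C → rt, 8 (1.5 equiv) added slowly; volatiles removed under vacuum
Reagents that add atoms: none
Why: Phosphine-catalysed oxa-Michael addition, in which the phosphonium enolate from PMe3 and 8 deprotonates the alcohol and the alkoxide adds to a second molecule of 8; no bond at the carbinol carbon is broken, so the (R) centre is retained, and the nearly neutral medium disfavours retro-addition.

Step 5
Reactants: 9 1-(4-methoxyphenyl)-3-{(1R)-1-[4-(triisopropylsilyloxy)phenyl]prop-2-enyloxy}propan-1-one
Product: 11 (2RS)-2-bromo-1-(4-methoxyphenyl)-3-{(1R)-1-[4-(triisopropylsilyloxy)phenyl]prop-2-enyloxy}propan-1-one, via trimethylsilyl enol ether 10 (not isolated)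
Conditions: LiN(SiMe3)2, Me3SiCl (premixed), THF, −78 °C; then N-bromosuccinimide, THF, −78 → −40 °C; aq. NaHCO3/Na2S2O3
Reagents that add atoms: N-bromosuccinimide, O=C1CCC(=O)N1Br; chlorotrimethylsilane, C[Si](C)(C)Cl (its silyl group stays only in 10)
Why: Kinetic enolisation with internal silyl quench, which traps the enolate before it can expel the β-alkoxide, followed by electrophilic bromination of the silyl enol ether, which should be much faster than attack of the bromine source on the terminal alkene; the new C–Br centre need not be controlled.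

Step 6
Reactants: 11 (2RS)-2-bromo-1-(4-methoxyphenyl)-3-{(1R)-1-[4-(triisopropylsilyloxy)phenyl]prop-2-enyloxy}propan-1-one
Product: 12 (2R,3R,4R)-3-(bromomethyl)-4-(4-methoxybenzoyl)-2-[4-(triisopropylsilyloxy)phenyl]tetrahydrofuran
Conditions: CuBr (10 mol%), CuBr2 (2 mol%), tris(2-pyridylmethyl)amine (12 mol%), degassed CH2Cl2 (0.05 M), rt → 40 °C; filtered through a short silica pad and concentrated, not fractionated
Reagents that add atoms: none
Why: The CuBr complex of tris(2-pyridylmethyl)amine (monovalent copper) reversibly abstracts bromine from either epimer of 11 to give the same planar, electrophilic C4 radical next to the ketone, and because this is a radical and not an enolate the β-oxygen O1 is not expelled. The radical adds to the internal vinyl carbon (C3) and closes the tetrahydrofuran ring O1–C2–C3–C4–C5 in the 5-exo-trig mode by forming C3–C4, after which the primary C9 radical takes bromine from the divalent copper bromide complex and returns the catalyst; this is a copper-catalysed atom-transfer radical cyclisation (intramolecular Kharasch addition) of an α-halo carbonyl compound onto an alkene, a known reaction type. C3 is controlled by the existing C2 centre: in the chair-like transition state of a 4-substituted hex-5-enyl-type radical the C2 aryl group lies pseudo-equatorial, which puts C9 trans to it. C4 is set under weaker control: the bulky, conjugated 4-methoxybenzoyl group should prefer the side of the forming ring away from C9, so 12 is the expected main isomer, but a share of the 3,4-cis epimer is likely and the bromide is taken on unfractionated, because C4 lies α to the ketone and is brought to the trans arrangement under the basic conditions of step 7. The selectivity the step needs is therefore only 2,3-trans, secured by the aryl group on C2, together with fast bromine return, which the added CuBr2 and the dilute solution should favour over attack of the C9 radical on the anisoyl ring or reduction of the C4 radical.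

Step 7
Reactants: 12 (2R,3R,4R)-3-(bromomethyl)-4-(4-methoxybenzoyl)-2-[4-(triisopropylsilyloxy)phenyl]tetrahydrofuran
Product: 15 [(2R,3S,4R)-4-(4-methoxybenzoyl)-2-[4-(triisopropylsilyloxy)phenyl]tetrahydrofuran-3-yl]methyl acetate, via C4-epimeric bromide 13 (not isolated), via C4-epimeric acetate 14 (not isolated)
Conditions: CsOAc (3 equiv), dry DMF, 50 °C; after the bromides are consumed, 1,8-diazabicyclo[5.4.0]undec-7-ene (DBU, 0.5 equiv), rt
Reagents that add atoms: caesium acetate, CC(=O)[O-].[Cs+]
Why: SN2 displacement of the primary C9 bromide by acetate, both in 12 and in its 3,4-cis epimer 13 (present from the closure and in slow acetate-mediated exchange with 12 at C4), then DBU-mediated epimerisation of the cis acetate 14 through the exocyclic enolate to the thermodynamically preferred all-trans 15; the weakly basic acetate should enolise the ketone too slowly for cyclopropane closure of C4 onto C9 to compete, DBU is added only once no bromide is left for the enolate to alkylate, and the enolate should keep O1 because the C5–O1 bond lies close to its nodal plane (ring opening would be a retro-5-endo-trig process).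

Step 8
Reactants: 15 [(2R,3S,4R)-4-(4-methoxybenzoyl)-2-[4-(triisopropylsilyloxy)phenyl]tetrahydrofuran-3-yl]methyl acetate
Product: 16 [(2R,3S,4R)-4-[(S)-hydroxy(4-methoxyphenyl)methyl]-2-[4-(triisopropylsilyloxy)phenyl]tetrahydrofuran-3-yl]methyl acetate
Conditions: Zn(BH4)2, Et2O, −20 → 0 °C; aq. NH4Cl
Reagents that add atoms: none
Why: Chelation-controlled hydride reduction, in which zinc bridges the ketone oxygen and O1 and holds the carbonyl syn to C5 so that hydride adds to the face anti to the C3 branch and gives the (S) carbinol (the Felkin–Anh model with C3 as the large group predicts the same face); the acetate should not be reduced at this temperature.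

Step 9
Reactants: 16 [(2R,3S,4R)-4-[(S)-hydroxy(4-methoxyphenyl)methyl]-2-[4-(triisopropylsilyloxy)phenyl]tetrahydrofuran-3-yl]methyl acetate
Product: 17 [(2R,3S,4R)-4-[(S)-acetoxy(4-methoxyphenyl)methyl]-2-[4-(triisopropylsilyloxy)phenyl]tetrahydrofuran-3-yl]methyl acetate
Conditions: Ac2O, pyridine, 4-(dimethylamino)pyridine (5 mol%), CH2Cl2, 0 °C → rt
Reagents that add atoms: acetic anhydride, CC(=O)OC(C)=O
Why: Nucleophile-catalysed acetylation of the secondary benzylic alcohol under basic conditions, which avoids ionisation of the electron-rich benzylic position and touches no stereocentre.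

Step 10
Reactants: 17 [(2R,3S,4R)-4-[(S)-acetoxy(4-methoxyphenyl)methyl]-2-[4-(triisopropylsilyloxy)phenyl]tetrahydrofuran-3-yl]methyl acetate
Product: 18 [(2R,3S,4R)-4-[(S)-acetoxy(4-methoxyphenyl)methyl]-2-(4-hydroxyphenyl)tetrahydrofuran-3-yl]methyl acetate (CNP0231272.1)
Conditions: Bu4NF, AcOH (1:1.2), THF, 0 °C
Reagents that add atoms: none
Why: Fluoride-mediated cleavage of the aryl silyl ether, buffered with acetic acid so that no free phenoxide is present to transfer acetyl groups or open the benzylic ether; both acetates should remain.

**Compound list**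

1 | 4-hydroxybenzaldehyde | O=Cc1ccc(O)cc1 | starting material
2 | 4-(triisopropylsilyloxy)benzaldehyde | O=Cc1ccc(O[Si](C(C)C)(C(C)C)C(C)C)cc1 | intermediate
3 | vinylmagnesium bromide | C=C[Mg]Br | starting material
4 | divinylzinc | C=C[Zn]C=C | intermediate
5 | (R)-1-[4-(triisopropylsilyloxy)phenyl]prop-2-en-1-ol | O[C@H](C=C)c1ccc(O[Si](C(C)C)(C(C)C)C(C)C)cc1 | intermediate
6 | 4'-methoxyacetophenone | COc1ccc(cc1)C(C)=O | starting material
7 | 3-(diisopropylamino)-1-(4-methoxyphenyl)propan-1-one (Mannich base) | COc1ccc(cc1)C(=O)CCN(C(C)C)C(C)C | intermediate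
8 | 1-(4-methoxyphenyl)prop-2-en-1-one | COc1ccc(cc1)C(=O)C=C | intermediate
9 | 1-(4-methoxyphenyl)-3-{(1R)-1-[4-(triisopropylsilyloxy)phenyl]prop-2-enyloxy}propan-1-one | COc1ccc(cc1)C(=O)CCO[C@H](C=C)c2ccc(O[Si](C(C)C)(C(C)C)C(C)C)cc2 | intermediate
10 | (Z)-trimethylsilyl enol ether of 9 | COc1ccc(cc1)/C(O[Si](C)(C)C)=C/CO[C@H](C=C)c2ccc(O[Si](C(C)C)(C(C)C)C(C)C)cc2 | intermediate
11 | (2RS)-2-bromo-1-(4-methoxyphenyl)-3-{(1R)-1-[4-(triisopropylsilyloxy)phenyl]prop-2-enyloxy}propan-1-one (both bromide epimers, C–Br centre left undefined) | COc1ccc(cc1)C(=O)C(Br)CO[C@H](C=C)c2ccc(O[Si](C(C)C)(C(C)C)C(C)C)cc2 | intermediate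
12 | (2R,3R,4R)-3-(bromomethyl)-4-(4-methoxybenzoyl)-2-[4-(triisopropylsilyloxy)phenyl]tetrahydrofuran (all-trans) | COc1ccc(cc1)C(=O)[C@H]2CO[C@@H](c3ccc(O[Si](C(C)C)(C(C)C)C(C)C)cc3)[C@@H]2CBr | intermediate
13 | (2R,3R,4S)-3-(bromomethyl)-4-(4-methoxybenzoyl)-2-[4-(triisopropylsilyloxy)phenyl]tetrahydrofuran (C4 epimer of 12, 3,4-cis) | COc1ccc(cc1)C(=O)[C@@H]2CO[C@@H](c3ccc(O[Si](C(C)C)(C(C)C)C(C)C)cc3)[C@@H]2CBr | intermediate
14 | [(2R,3S,4S)-4-(4-methoxybenzoyl)-2-[4-(triisopropylsilyloxy)phenyl]tetrahydrofuran-3-yl]methyl acetate (C4 epimer of 15) | COc1ccc(cc1)C(=O)[C@@H]2CO[C@@H](c3ccc(O[Si](C(C)C)(C(C)C)C(C)C)cc3)[C@@H]2COC(C)=O | intermediate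
15 | [(2R,3S,4R)-4-(4-methoxybenzoyl)-2-[4-(triisopropylsilyloxy)phenyl]tetrahydrofuran-3-yl]methyl acetate | COc1ccc(cc1)C(=O)[C@H]2CO[C@@H](c3ccc(O[Si](C(C)C)(C(C)C)C(C)C)cc3)[C@@H]2COC(C)=O | intermediate
16 | [(2R,3S,4R)-4-[(S)-hydroxy(4-methoxyphenyl)methyl]-2-[4-(triisopropylsilyloxy)phenyl]tetrahydrofuran-3-yl]methyl acetate | COc1ccc(cc1)[C@@H](O)[C@H]2CO[C@@H](c3ccc(O[Si](C(C)C)(C(C)C)C(C)C)cc3)[C@@H]2COC(C)=O | intermediate
17 | [(2R,3S,4R)-4-[(S)-acetoxy(4-methoxyphenyl)methyl]-2-[4-(triisopropylsilyloxy)phenyl]tetrahydrofuran-3-yl]methyl acetate | COc1ccc(cc1)[C@@H](OC(C)=O)[C@H]2CO[C@@H](c3ccc(O[Si](C(C)C)(C(C)C)C(C)C)cc3)[C@@H]2COC(C)=O | intermediate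
18 | [(2R,3S,4R)-4-[(S)-acetoxy(4-methoxyphenyl)methyl]-2-(4-hydroxyphenyl)tetrahydrofuran-3-yl]methyl acetate (CNP0231272.1) | COc1ccc([C@@H](OC(C)=O)[C@H]2CO[C@@H](c3ccc(O)cc3)[C@@H]2COC(C)=O)cc1 | target

**Step count**

Total: 10 steps. Longest linear sequence: 9 steps (steps 1, 2, 4, 5, 6, 7, 8, 9, 10 from 4-hydroxybenzaldehyde); step 3 is a one-step side branch.

**Steps most likely to fail**

1. Step 6 (key step). The monovalent copper complex may reduce the C4 radical to the enolate, which would then lose the allylic alkoxide by β-elimination. Bromine return from divalent copper may also lag, so that the C9 radical is lost to the anisoyl ring. The fallback keeps the same C3–C4 closure but runs it as a metal-free iodine-atom-transfer radical chain, with no reductant present. It sets out from 11: NaI in acetone at rt in the dark (Finkelstein exchange) should give the α-iodo ketone F1. Hexabutylditin (10 mol%) under a sunlamp in benzene at rt should then give, through the same chair-like 5-exo closure, the all-trans 3-(iodomethyl)tetrahydrofuran F2 and its C4 epimer F3. CsOAc in dry DMF followed by DBU, as in step 7, displaces the iodide and equilibrates C4 through the epimeric acetate 14, so the fallback comes back to the route at 15.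

2. Step 4. Phosphine-triggered oligomerisation of vinyl ketone 8 may outrun addition of the hindered secondary alkoxide, or the adduct may revert on concentration. The fallback builds the ketone after the ether and sets out from 5. Cyanoethylation with acrylonitrile (KOtBu 5 mol%, THF, 0 °C → rt) should give the nitrile F4. Addition of 4-methoxyphenylmagnesium bromide (CuBr 2 mol%, THF, 0 °C → rt) and hydrolysis of the resulting ketimine F5 in aqueous acetate buffer (pH 5) should then deliver the ketone. It comes back to the route at 9; step 3 and compound 8 are then not needed.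

3. Step 8. Facial selectivity of hydride delivery may be poor if zinc does not chelate O1 (its lone pair is flanked by the C2 aryl group) and the bias from C4 alone is weak. The fallback replaces substrate control by reagent control and sets out from 15. Corey–Bakshi–Shibata reduction with (R)-1-methyl-3,3-diphenyltetrahydro-1H,3H-pyrrolo[1,2-c][1,3,2]oxazaborole (10–20 mol%) and BH3·SMe2 in toluene at −20 °C should deliver hydride to the face that gives the (S) carbinol, with the aryl group acting as the large substituent. It comes back to the route at 16 and creates no new compound, F0; material of the wrong configuration could be returned to 15 by Dess–Martin oxidation.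

**Further compounds**

F1 | step 6 | (2RS)-2-iodo-1-(4-methoxyphenyl)-3-{(1R)-1-[4-(triisopropylsilyloxy)phenyl]prop-2-enyloxy}propan-1-one | COc1ccc(cc1)C(=O)C(I)CO[C@H](C=C)c2ccc(O[Si](C(C)C)(C(C)C)C(C)C)cc2
F2 | step 6 | (2R,3R,4R)-3-(iodomethyl)-4-(4-methoxybenzoyl)-2-[4-(triisopropylsilyloxy)phenyl]tetrahydrofuran | COc1ccc(cc1)C(=O)[C@H]2CO[C@@H](c3ccc(O[Si](C(C)C)(C(C)C)C(C)C)cc3)[C@@H]2CI
F3 | step 6 | (2R,3R,4S)-3-(iodomethyl)-4-(4-methoxybenzoyl)-2-[4-(triisopropylsilyloxy)phenyl]tetrahydrofuran | COc1ccc(cc1)C(=O)[C@@H]2CO[C@@H](c3ccc(O[Si](C(C)C)(C(C)C)C(C)C)cc3)[C@@H]2CI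
F4 | step 4 | 3-{(1R)-1-[4-(triisopropylsilyloxy)phenyl]prop-2-enyloxy}propanenitrile | N#CCCO[C@H](C=C)c1ccc(O[Si](C(C)C)(C(C)C)C(C)C)cc1
F5 | step 4 | 1-(4-methoxyphenyl)-3-{(1R)-1-[4-(triisopropylsilyloxy)phenyl]prop-2-enyloxy}propan-1-imine | COc1ccc(cc1)C(=N)CCO[C@H](C=C)c2ccc(O[Si](C(C)C)(C(C)C)C(C)C)cc2
F0 | step 8 | none | none
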